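**Plan**
- Retrosynthetic cuts: C7–OH and C8–H (hydroboration–oxidation of a C7=C8 enol ether); then C7=C8 (olefination, the ester carbon becoming C9); then the ring B phenol O–C8 bond (carbene O–H insertion); then the ring A phenol O–glyceryl bond (Mitsunobu).
- Forward: the ring A aldehyde and the ring B aryloxy-phosphonoacetate are made separately and joined at C7=C8. The ester is reduced and silylated, the alkene is hydroborated, and the protecting groups are removed. No ring is formed.
- Enabling feature: C7 (benzylic CH–OH on ring A) and C8 (CH–O–ring B) are adjacent CH centres in a threo relation. Syn addition of H and OH across an (E)-C7=C8 enol ether with ring A cis to C9 gives exactly this pair.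
- Stereochemistry: the relative configuration comes from the alkene geometry (kinetic diaryl-phosphonate olefination). The absolute configuration comes from the pinene enantiomer in the borane.

Key step: step 8

Assumption: locants follow the neolignan convention (C7 benzylic carbon on ring A, C8 the carbon bearing the ring B aryloxy group, C9 the hydroxymethyl carbon; ring A carries the glyceryl ether, ring B the two methoxy groups and the hydroxypropyl chain); the four starting materials are taken as purchasable; the facial preference of IpcBH2 is assigned from its established behaviour with (E)-disubstituted and trisubstituted alkenes, and the antipodal borane would be used in the same step if the sense proved opposite.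

**Step 1**
Reactants: 1 vanillin; 2 2,2-dimethyl-1,3-dioxan-5-ol
Product: 3 4-[(2,2-dimethyl-1,3-dioxan-5-yl)oxy]-3-methoxybenzaldehyde
Conditions: PPh3, DIAD, THF, 0 °C → rt
Reagents that add atoms: none
Why: Mitsunobu etherification, in which the acidic phenol of vanillin displaces the oxyphosphonium of the secondary alcohol; C5 of the dioxane is not stereogenic, so the inversion has no consequence.

**Step 2**
Reactants: 4 4-(3-hydroxypropyl)-2,6-dimethoxyphenol
Product: 5 4-{3-[(tert-butyldimethylsilyl)oxy]propyl}-2,6-dimethoxyphenol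
Conditions: TBSCl (1.05 equiv), imidazole, CH2Cl2, 0 °C
Reagents that add atoms: tert-butyldimethylsilyl chloride, CC(C)(C)[Si](C)(C)Cl
Why: Chemoselective imidazole-promoted silylation, the unhindered primary alcohol reacting ahead of a phenol that is flanked by two methoxy groups and hydrogen-bonded to them.

**Step 3**
Reactants: 6 ethyl 2-(diphenoxyphosphoryl)acetate
Product: 7 ethyl 2-diazo-2-(diphenoxyphosphoryl)acetate
Conditions: 4-acetamidobenzenesulfonyl azide, DBU, MeCN, 0 °C → rt
Reagents that add atoms: 4-acetamidobenzenesulfonyl azide, CC(=O)Nc1ccc(cc1)S(=O)(=O)N=[N+]=[N-]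
Why: Regitz diazo transfer to an active methylene compound; the diphenyl phosphonoacetate is acidic enough to be deprotonated by DBU.

**Step 4**
Reactants: 5 4-{3-[(tert-butyldimethylsilyl)oxy]propyl}-2,6-dimethoxyphenol; 7 ethyl 2-diazo-2-(diphenoxyphosphoryl)acetate
Product: 8 ethyl 2-(4-{3-[(tert-butyldimethylsilyl)oxy]propyl}-2,6-dimethoxyphenoxy)-2-(diphenoxyphosphoryl)acetate (racemic)
Conditions: Rh2(OAc)4 (1 mol%), toluene, 80 °C
Reagents that add atoms: none
Why: Rhodium carbenoid O–H insertion, the electrophilic acceptor-substituted carbenoid being captured by the phenol oxygen (oxonium ylide, then proton shift); the new stereocentre forms racemic and is erased in step 5.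

**Step 5**
Reactants: 3 4-[(2,2-dimethyl-1,3-dioxan-5-yl)oxy]-3-methoxybenzaldehyde; 8 ethyl 2-(4-{3-[(tert-butyldimethylsilyl)oxy]propyl}-2,6-dimethoxyphenoxy)-2-(diphenoxyphosphoryl)acetate
Product: 9 ethyl (E)-2-(4-{3-[(tert-butyldimethylsilyl)oxy]propyl}-2,6-dimethoxyphenoxy)-3-{4-[(2,2-dimethyl-1,3-dioxan-5-yl)oxy]-3-methoxyphenyl}prop-2-enoate (ring A cis to the ester carbon C9)
Conditions: NaH, THF, −78 °C → 0 °C
Reagents that add atoms: none
Why: Horner–Wadsworth–Emmons olefination in its diaryl phosphonate variant, where fast, irreversible collapse of the kinetically preferred adduct places the aldehyde aryl cis to the ester, the sense known for α-alkyl and α-halo diaryl phosphonoacetates; this fixes the (E)-geometry.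

**Step 6**
Reactants: 9 the (E)-ester
Product: 10 (E)-2-(4-{3-[(tert-butyldimethylsilyl)oxy]propyl}-2,6-dimethoxyphenoxy)-3-{4-[(2,2-dimethyl-1,3-dioxan-5-yl)oxy]-3-methoxyphenyl}prop-2-en-1-ol
Conditions: i-Bu2AlH, CH2Cl2, −78 °C; aq. KNaC4H4O6
Reagents that add atoms: none
Why: 1,2-Reduction of an α,β-unsaturated ester to the allylic alcohol by i-Bu2AlH; the enol ether, silyl ether and acetonide are inert and the alkene geometry is untouched.

**Step 7**
Reactants: 10 the (E)-allylic alcohol
Product: 11 (E)-enol ether bis(silyl ether): the C9 tert-butyldimethylsilyl ether of 10, ring A cis to C9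
Conditions: TBSCl, imidazole, DMF, rt
Reagents that add atoms: tert-butyldimethylsilyl chloride, CC(C)(C)[Si](C)(C)Cl
Why: Standard imidazole-promoted silylation of a primary allylic alcohol, so that the hydroxyl neither consumes nor directs the borane in the next step.

**Step 8**
Reactants: 11 the (E)-enol ether bis(silyl ether)
Product: 13 (1R,2R)-3-[(tert-butyldimethylsilyl)oxy]-2-(4-{3-[(tert-butyldimethylsilyl)oxy]propyl}-2,6-dimethoxyphenoxy)-1-{4-[(2,2-dimethyl-1,3-dioxan-5-yl)oxy]-3-methoxyphenyl}propan-1-ol [(7R,8R), threo], via benzylic borane 12 (not isolated)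
Conditions: IpcBH2 [from (1S)-(−)-α-pinene, titrated THF solution, 2 equiv], THF, −25 °C → 0 °C; then 3 M NaOH, 30% H2O2, 0 °C
Reagents that add atoms: hydrogen peroxide, OO
Why: The B–H bond of IpcBH2 adds across C7=C8 in a concerted four-centre syn transition state with boron on C7, the less substituted carbon and the nucleophilic terminus beta to the enol ether oxygen, and hydrogen on C8; alkaline H2O2 then exchanges boron for hydroxyl with retention by 1,2-migration in the boron hydroperoxide ate complex. The closest known reaction type is the asymmetric hydroboration–oxidation of trisubstituted alkenes and of enol ethers with isopinocampheylboranes, and no ring is closed. C7 and C8 become stereocentres together: their threo relation follows from syn addition to the (E)-alkene in which ring A and C9 are cis, and their absolute (7R,8R) sense from the borane made from (−)-α-pinene, which by the empirical model for this reagent should attack the face of C7 that leads to 7R. The step needs regio-, diastereo- and enantioselectivity, secured in turn by the oxygen on C8 together with the lower substitution at C7, by the defined alkene geometry, and by the reagent. Oxidising the β-aryloxyborane 12 cold should forestall loss of the ring B aryloxide by β-elimination.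

**Step 9**
Reactants: 13 the (7R,8R)-alcohol bis(silyl ether)
Product: 14 (1R,2R)-1-{4-[(2,2-dimethyl-1,3-dioxan-5-yl)oxy]-3-methoxyphenyl}-2-[4-(3-hydroxypropyl)-2,6-dimethoxyphenoxy]propane-1,3-diol
Conditions: Bu4NF, THF, 0 °C → rt
Reagents that add atoms: none
Why: Fluoride-driven cleavage of both primary silyl ethers (desilylation through the strong Si–F bond); the acetonide, the aryl ethers and both stereocentres are inert, and with no free phenol there is no quinone methide pathway.

**Step 10**
Reactants: 14 the acetonide triol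
Product: 15 (1R,2R)-1-{4-[(1,3-dihydroxypropan-2-yl)oxy]-3-methoxyphenyl}-2-[4-(3-hydroxypropyl)-2,6-dimethoxyphenoxy]propane-1,3-diol (CNP0324330.2)
Conditions: AcOH–H2O (4:1), rt
Reagents that add atoms: none
Why: Acid-catalysed hydrolysis of the six-membered isopropylidene acetal, under conditions mild enough that the benzylic C7–O bond, deactivated by the neighbouring aryloxy group, should not ionise and C7 should not epimerise.

**Compound list**
1 | vanillin (4-hydroxy-3-methoxybenzaldehyde) | COc1cc(C=O)ccc1O | starting material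
2 | 2,2-dimethyl-1,3-dioxan-5-ol | OC1COC(C)(C)OC1 | starting material
3 | 4-[(2,2-dimethyl-1,3-dioxan-5-yl)oxy]-3-methoxybenzaldehyde | COc1cc(C=O)ccc1OC1COC(C)(C)OC1 | intermediate
4 | 4-(3-hydroxypropyl)-2,6-dimethoxyphenol | COc1cc(CCCO)cc(OC)c1O | starting material
5 | 4-{3-[(tert-butyldimethylsilyl)oxy]propyl}-2,6-dimethoxyphenol | COc1cc(CCCO[Si](C)(C)C(C)(C)C)cc(OC)c1O | intermediate
6 | ethyl 2-(diphenoxyphosphoryl)acetate | CCOC(=O)CP(=O)(Oc1ccccc1)Oc1ccccc1 | starting material
7 | ethyl 2-diazo-2-(diphenoxyphosphoryl)acetate | CCOC(=O)C(=[N+]=[N-])P(=O)(Oc1ccccc1)Oc1ccccc1 | intermediate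
8 | ethyl 2-(4-{3-[(tert-butyldimethylsilyl)oxy]propyl}-2,6-dimethoxyphenoxy)-2-(diphenoxyphosphoryl)acetate, racemic | CCOC(=O)C(Oc1c(OC)cc(CCCO[Si](C)(C)C(C)(C)C)cc1OC)P(=O)(Oc1ccccc1)Oc1ccccc1 | intermediate
9 | ethyl (E)-2-(aryloxy)-3-arylprop-2-enoate, ring A cis to the ester | COc1cc(/C=C(/Oc2c(OC)cc(CCCO[Si](C)(C)C(C)(C)C)cc2OC)C(=O)OCC)ccc1OC1COC(C)(C)OC1 | intermediate
10 | (E)-2-(aryloxy)-3-arylprop-2-en-1-ol, ring A cis to C9 | COc1cc(/C=C(/Oc2c(OC)cc(CCCO[Si](C)(C)C(C)(C)C)cc2OC)CO)ccc1OC1COC(C)(C)OC1 | intermediate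
11 | (E)-enol ether bis(tert-butyldimethylsilyl ether), ring A cis to C9 | COc1cc(/C=C(/Oc2c(OC)cc(CCCO[Si](C)(C)C(C)(C)C)cc2OC)CO[Si](C)(C)C(C)(C)C)ccc1OC1COC(C)(C)OC1 | intermediate
12 | C7-(isopinocampheyl)hydroborane adduct of 11, B on C7 and H on C8 added syn, spatial arrangement as in 13 | COc1cc([C@@H]([BH][C@H]2C[C@H]3C[C@@H]([C@@H]2C)C3(C)C)[C@@H](CO[Si](C)(C)C(C)(C)C)Oc2c(OC)cc(CCCO[Si](C)(C)C(C)(C)C)cc2OC)ccc1OC1COC(C)(C)OC1 | intermediate
13 | (7R,8R)-threo alcohol with both primary hydroxyls as tert-butyldimethylsilyl ethers and the glyceryl diol as acetonide | COc1cc([C@@H](O)[C@@H](CO[Si](C)(C)C(C)(C)C)Oc2c(OC)cc(CCCO[Si](C)(C)C(C)(C)C)cc2OC)ccc1OC1COC(C)(C)OC1 | intermediate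
14 | (7R,8R)-triol acetonide | COc1cc([C@@H](O)[C@@H](CO)Oc2c(OC)cc(CCCO)cc2OC)ccc1OC1COC(C)(C)OC1 | intermediate
15 | (1R,2R)-1-{4-[(1,3-dihydroxypropan-2-yl)oxy]-3-methoxyphenyl}-2-[4-(3-hydroxypropyl)-2,6-dimethoxyphenoxy]propane-1,3-diol | COc1cc([C@@H](O)[C@@H](CO)Oc2c(OC)cc(CCCO)cc2OC)ccc1OC(CO)CO | target

**Totals**
Total step count: 10. Longest linear sequence: 8 steps (steps 3 to 10 from compound 6; equally steps 2 and 4 to 10 from compound 4).

**Steps most likely to fail**

1. Step 8. What may go wrong: the borane discriminates poorly between the two faces of this hindered aryl enol ether, or the ring B aryloxide is lost from the β-aryloxyborane before oxidation.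
Fallback: setting out from 11, the alkene is hydroborated with excess BH3·SMe2 in THF at 0 °C. This smaller, faster reagent should still add syn with boron on C7 and give the racemic threo C7-monoalkylborane F1. Oxidation in the same flask (NaOH, H2O2, 0 °C) gives the racemic threo alcohol F2. Resolution of F2 by preparative chromatography on a chiral stationary phase gives the (7R,8R) enantiomer, which is 13, and the route continues with step 9. The absolute configuration then comes from resolution and no longer from reagent control.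

2. Step 5. What may go wrong: the kinetic preference of the olefination erodes, or the ester isomerises toward the more stable geometry, so that 9 forms mixed with its (Z)-isomer.
Fallback: setting out from such an isomer mixture of 9, the thermodynamic isomer is used and C7 is corrected afterwards.
- Equilibration with catalytic I2 in toluene under visible light should converge the mixture on the (Z)-ester F3 (ring A trans to the ester).
- Reduction with i-Bu2AlH gives the (Z)-allylic alcohol F4, and silylation (TBSCl, imidazole) gives the (Z)-enol ether bis(silyl ether) F5.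
- Hydroboration with IpcBH2 made from (+)-α-pinene gives the benzylic borane F6 (not isolated). Oxidation with NaOH and H2O2 gives the erythro (7S,8R)-alcohol F7, since syn addition to the (Z)-alkene places OH and O-aryl erythro.
- Mitsunobu inversion at C7 with 4-nitrobenzoic acid (PPh3, DIAD) gives the (7R,8R) 4-nitrobenzoate F8. Methanolysis (K2CO3, MeOH) comes back to the route at 13.

3. Step 4. What may go wrong: the electrophilic carbenoid attacks the electron-rich ring B or its methoxy oxygens, or dimerises, faster than it inserts into the hindered phenol O–H bond.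
Fallback: setting out from 6, deprotonation (NaH, THF) and bromination with N-bromosuccinimide gives ethyl 2-bromo-2-(diphenoxyphosphoryl)acetate F9. SN2 displacement of bromide by the potassium phenoxide of 5 (K2CO3, acetone), as is routine for phenols and bromomalonates, comes back to the route at 8.

**Further compounds**
F1 | step 8 | racemic threo C7-monoalkylborane of 11 (not isolated) | COc1cc([C@@H](B)[C@@H](CO[Si](C)(C)C(C)(C)C)Oc2c(OC)cc(CCCO[Si](C)(C)C(C)(C)C)cc2OC)ccc1OC1COC(C)(C)OC1.COc1cc([C@H](B)[C@H](CO[Si](C)(C)C(C)(C)C)Oc2c(OC)cc(CCCO[Si](C)(C)C(C)(C)C)cc2OC)ccc1OC1COC(C)(C)OC1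
F2 | step 8 | racemic threo alcohol (13 and its enantiomer, 1:1) | COc1cc([C@@H](O)[C@@H](CO[Si](C)(C)C(C)(C)C)Oc2c(OC)cc(CCCO[Si](C)(C)C(C)(C)C)cc2OC)ccc1OC1COC(C)(C)OC1.COc1cc([C@H](O)[C@H](CO[Si](C)(C)C(C)(C)C)Oc2c(OC)cc(CCCO[Si](C)(C)C(C)(C)C)cc2OC)ccc1OC1COC(C)(C)OC1
F3 | step 5 | ethyl (Z)-2-(aryloxy)-3-arylprop-2-enoate, geometric isomer of 9 | COc1cc(/C=C(\Oc2c(OC)cc(CCCO[Si](C)(C)C(C)(C)C)cc2OC)C(=O)OCC)ccc1OC1COC(C)(C)OC1
F4 | step 5 | (Z)-allylic alcohol, geometric isomer of 10 | COc1cc(/C=C(\Oc2c(OC)cc(CCCO[Si](C)(C)C(C)(C)C)cc2OC)CO)ccc1OC1COC(C)(C)OC1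
F5 | step 5 | (Z)-enol ether bis(silyl ether), geometric isomer of 11 | COc1cc(/C=C(\Oc2c(OC)cc(CCCO[Si](C)(C)C(C)(C)C)cc2OC)CO[Si](C)(C)C(C)(C)C)ccc1OC1COC(C)(C)OC1
F6 | step 5 | C7-(isopinocampheyl)hydroborane adduct of F5, Ipc from (+)-α-pinene (not isolated) | COc1cc([C@H]([BH][C@@H]2C[C@@H]3C[C@H]([C@H]2C)C3(C)C)[C@@H](CO[Si](C)(C)C(C)(C)C)Oc2c(OC)cc(CCCO[Si](C)(C)C(C)(C)C)cc2OC)ccc1OC1COC(C)(C)OC1
F7 | step 5 | erythro (7S,8R)-alcohol, C7 epimer of 13 | COc1cc([C@H](O)[C@@H](CO[Si](C)(C)C(C)(C)C)Oc2c(OC)cc(CCCO[Si](C)(C)C(C)(C)C)cc2OC)ccc1OC1COC(C)(C)OC1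
F8 | step 5 | (7R,8R) 4-nitrobenzoate of 13 | COc1cc([C@@H](OC(=O)c2ccc(cc2)[N+](=O)[O-])[C@@H](CO[Si](C)(C)C(C)(C)C)Oc2c(OC)cc(CCCO[Si](C)(C)C(C)(C)C)cc2OC)ccc1OC1COC(C)(C)OC1
F9 | step 4 | ethyl 2-bromo-2-(diphenoxyphosphoryl)acetate | CCOC(=O)C(Br)P(=O)(Oc1ccccc1)Oc1ccccc1
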